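**Plan**
1. Feature: in the dihydropyranone ring (O1, C2, C3, C4, C5, C6) the C4 carbonyl lies between C3H2 and C5H2, and both C2 and C6 carry oxygen. C4 can therefore be treated as a doubly nucleophilic acyl carbon, with C2–C3 and C5–C6 as two epoxide-derived units.
2. Cuts: first O1–C6 (cyclodehydration of a C2-oxygenated C4,C6-diketone); then C3–C4 and C4–C5 at a dithiane carbon standing for C4 (epoxide 5 + silyl dithiane 6 + propylene oxide 7); then side-chain C1'–C2' (oleyl Grignard + (R)-epichlorohydrin).
3. Forward: C18 + C3 gives the C21 epoxide; a one-flask anion relay joins epoxide, dithiane and propylene oxide into the full C25 chain; dithiane hydrolysis and carbinol oxidation give the 1,3-diketone; the only ring closes last through O1–C6.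
4. Stereochemistry: C2 (R) comes from (R)-epichlorohydrin and its C–O bond is never broken; the Z alkene comes from oleyl bromide; the propylene oxide centre is erased by oxidation.

Key step: step 3

Remark 1: ring atoms are labelled O1, C2 (stereocentre), C3, C4 (C=O), C5, C6 (C–CH3); side-chain carbons are primed.
Remark 2: isomerically pure (Z)-1-bromooctadec-9-ene is taken as the commercial C18 block. (S)-Propylene oxide is used instead of the racemate only so that 11 and 12 are single diastereomers.
Remark 3: organometallic steps are quenched with aqueous NH4Cl.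

**Step 1**
Reactants: 1 (Z)-1-bromooctadec-9-ene (oleyl bromide); 2 (R)-epichlorohydrin
Product: 4 (R,Z)-1-chlorohenicos-12-en-2-ol, via oleylmagnesium bromide 3 (not isolated)
Conditions: Mg, THF, rt → 40 °C; then 2, CuI (10 mol%), THF, −40 → −20 °C; aq. NH4Cl
Reagents that add atoms: none
Why: Copper-catalysed Grignard opening of a terminal epoxide, in which the organocopper attacks the unsubstituted epoxide carbon of 2 much faster than it displaces chloride at low temperature, so the carbinol centre of 2 is carried over unchanged as the R chlorohydrin and the remote Z alkene is a spectator.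

**Step 2**
Reactants: 4 (R,Z)-1-chlorohenicos-12-en-2-ol
Product: 5 (R,Z)-2-(nonadec-10-en-1-yl)oxirane
Conditions: NaOH (powdered), Et2O, rt
Reagents that add atoms: none
Why: Intramolecular Williamson closure of a 1,2-chlorohydrin, in which the alkoxide displaces chloride at the primary carbon and the C–O bond at the stereocentre is not involved, so 5 keeps the R configuration.

**Step 3**
Reactants: 5 (R,Z)-2-(nonadec-10-en-1-yl)oxirane; 6 2-(tert-butyldimethylsilyl)-1,3-dithiane; 7 (S)-propylene oxide
Product: 11 (S)-1-{2-[(R,Z)-2-(tert-butyldimethylsilyloxy)henicos-12-en-1-yl]-1,3-dithian-2-yl}propan-2-ol, via lithiated silyl dithiane 8 (not isolated), via lithium alkoxide 9 (not isolated), via Brook-shifted lithiodithiane 10 (not isolated)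
Conditions: 6, t-BuLi, Et2O, −78 → −45 °C; 5, Et2O, −78 → −25 °C; then 7, THF/HMPA, −78 → 0 °C; aq. NH4Cl
Reagents that add atoms: none
Why: t-BuLi deprotonates 6 to the silyl-stabilised anion 8, which opens 5 by SN2 attack at its unsubstituted carbon (C3–C4 bond) to give alkoxide 9; 9 persists in ether, but the THF/HMPA added with 7 triggers a 1,4-Brook shift of silicon from carbon to oxygen, and the resulting dithiane anion 10 opens 7 at its CH2 (C4–C5 bond). This is the known three-component anion relay (Brook-mediated linchpin) coupling of a 2-silyl-1,3-dithiane with two different terminal epoxides. No ring is closed in this step. No stereocentre is created: C2 and the methyl carbinol centre come unchanged from 5 and 7, because attack occurs only at the CH2 termini and neither C–O bond is broken. The step needs order selectivity (which epoxide ends up silylated), secured by the solvent-gated rearrangement and the order of addition, and regioselectivity, secured by the steric bias of monosubstituted epoxides; t-BuLi is consumed before 5 is added and the isolated Z alkene offers no site for the dithiane anions. The silyl shift also differentiates the two oxygens, leaving only the methyl carbinol free for the later oxidation.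

**Step 4**
Reactants: 11 (S)-1-{2-[(R,Z)-2-(tert-butyldimethylsilyloxy)henicos-12-en-1-yl]-1,3-dithian-2-yl}propan-2-ol
Product: 12 (2S,6R,16Z)-6-(tert-butyldimethylsilyloxy)-2-hydroxypentacos-16-en-4-one
Conditions: MeI (excess), CaCO3, MeCN/THF/H2O, 45 °C
Reagents that add atoms: water, O
Why: Alkylative dithiane hydrolysis, in which S-methylation turns sulfur into a leaving group and water adds to the thionium ion, run in a neutral carbonate-buffered medium that should leave the TBS ether, the free carbinol and the Z alkene (which halonium or mercury(II) reagents could attack) untouched.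

**Step 5**
Reactants: 12 (2S,6R,16Z)-6-(tert-butyldimethylsilyloxy)-2-hydroxypentacos-16-en-4-one
Product: 13 (6R,16Z)-6-(tert-butyldimethylsilyloxy)pentacos-16-ene-2,4-dione
Conditions: IBX, EtOAc, 75 °C
Reagents that add atoms: none
Why: Hypervalent-iodine oxidation of a β-hydroxy ketone to the β-diketone under conditions that are neither basic nor strongly acidic, so the β-silyloxy ketone should not eliminate, the alkene is inert, sulfur is already gone, and the only stereocentre lost is the one no longer needed.

**Step 6**
Reactants: 13 (6R,16Z)-6-(tert-butyldimethylsilyloxy)pentacos-16-ene-2,4-dione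
Product: 16 (R)-6-methyl-2-[(Z)-nonadec-10-en-1-yl]-2,3-dihydro-4H-pyran-4-one, via hydroxy diketone 14 (not isolated), via cyclic hemiketal 15 (not isolated)
Conditions: TFA, CH2Cl2 (trace H2O), 0 °C → rt
Reagents that add atoms: none
Why: Acid cleaves the secondary TBS ether to 14, the C2 hydroxyl adds to the C6 carbonyl (6-exo-trig hemiketalisation to 15) and acid-catalysed loss of water gives the conjugated vinylogous ester as the thermodynamic sink, which is the standard cyclodehydration of δ-hydroxy-β-diketones to 2,3-dihydro-4H-pyran-4-ones and retains the C2–O bond and hence the R configuration.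

**Compound list**
1 | (Z)-1-bromooctadec-9-ene (oleyl bromide) | CCCCCCCC/C=C\CCCCCCCCBr | starting material
2 | (R)-epichlorohydrin [(R)-2-(chloromethyl)oxirane] | ClC[C@H]1CO1 | starting material
3 | (Z)-octadec-9-en-1-ylmagnesium bromide | CCCCCCCC/C=C\CCCCCCCC[Mg]Br | intermediate
4 | (R,Z)-1-chlorohenicos-12-en-2-ol | CCCCCCCC/C=C\CCCCCCCCC[C@@H](O)CCl | intermediate
5 | (R,Z)-2-(nonadec-10-en-1-yl)oxirane | CCCCCCCC/C=C\CCCCCCCCC[C@@H]1CO1 | intermediate
6 | 2-(tert-butyldimethylsilyl)-1,3-dithiane | CC(C)(C)[Si](C)(C)C1SCCCS1 | starting material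
7 | (S)-propylene oxide [(S)-2-methyloxirane] | C[C@H]1CO1 | starting material
8 | 2-lithio-2-(tert-butyldimethylsilyl)-1,3-dithiane | [Li]C1([Si](C)(C)C(C)(C)C)SCCCS1 | intermediate
9 | lithium (R,Z)-1-[2-(tert-butyldimethylsilyl)-1,3-dithian-2-yl]henicos-12-en-2-olate | CCCCCCCC/C=C\CCCCCCCCC[C@@H]([O-])CC1([Si](C)(C)C(C)(C)C)SCCCS1.[Li+] | intermediate
10 | 2-lithio-2-[(R,Z)-2-(tert-butyldimethylsilyloxy)henicos-12-en-1-yl]-1,3-dithiane | CCCCCCCC/C=C\CCCCCCCCC[C@@H](O[Si](C)(C)C(C)(C)C)CC1([Li])SCCCS1 | intermediate
11 | (S)-1-{2-[(R,Z)-2-(tert-butyldimethylsilyloxy)henicos-12-en-1-yl]-1,3-dithian-2-yl}propan-2-ol | CCCCCCCC/C=C\CCCCCCCCC[C@@H](O[Si](C)(C)C(C)(C)C)CC1(C[C@H](C)O)SCCCS1 | intermediate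
12 | (2S,6R,16Z)-6-(tert-butyldimethylsilyloxy)-2-hydroxypentacos-16-en-4-one | CCCCCCCC/C=C\CCCCCCCCC[C@@H](O[Si](C)(C)C(C)(C)C)CC(=O)C[C@H](C)O | intermediate
13 | (6R,16Z)-6-(tert-butyldimethylsilyloxy)pentacos-16-ene-2,4-dione | CCCCCCCC/C=C\CCCCCCCCC[C@@H](O[Si](C)(C)C(C)(C)C)CC(=O)CC(C)=O | intermediate
14 | (6R,16Z)-6-hydroxypentacos-16-ene-2,4-dione | CCCCCCCC/C=C\CCCCCCCCC[C@@H](O)CC(=O)CC(C)=O | intermediate
15 | (6R)-2-hydroxy-2-methyl-6-[(Z)-nonadec-10-en-1-yl]oxan-4-one (both C2 epimers) | CCCCCCCC/C=C\CCCCCCCCC[C@@H]1CC(=O)CC(C)(O)O1 | intermediate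
16 | (R)-6-methyl-2-[(Z)-nonadec-10-en-1-yl]-2,3-dihydro-4H-pyran-4-one | CCCCCCCC/C=C\CCCCCCCCC[C@@H]1CC(=O)C=C(C)O1 | target

Total step count: 6
Longest linear sequence: 6 steps (1 → 16)

**Steps most likely to fail**

Step 3. The silyl migration may occur too early or not at all. If it occurs in ether, the relayed anion would consume a second molecule of 5. If it fails after the solvent switch, the sequence would stop at the two-component adduct. Proton transfer could also quench the relayed anion before it meets 7. The fallback sets out from 5 and returns at 11, and replaces the relay by two separate dithiane alkylations. 1,3-Dithiane and n-BuLi in THF at −30 °C would give 2-lithio-1,3-dithiane F1, which opens 5 at its CH2 to give (R,Z)-1-(1,3-dithian-2-yl)henicos-12-en-2-ol F2. TBSCl and imidazole in DMF would then give tert-butyl{[(R,Z)-1-(1,3-dithian-2-yl)henicos-12-en-2-yl]oxy}dimethylsilane F3. Deprotonation of this with t-BuLi in THF/HMPA at −78 °C would generate anion 10 directly, and addition of 7 would give 11.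

Step 6. Acid may promote β-elimination of the C2 oxygen in competition with ring closure, erode the C2 configuration through reversible ring opening of the product, or desilylate too slowly. The fallback sets out from 12 and returns at 16. It forms the O1–C6 bond by oxypalladation instead of ketalisation, so neither a 1,3-diketone nor strong acid is needed. MsCl and Et3N in CH2Cl2 at 0 °C would convert 12 into (2S,6R,16Z)-6-(tert-butyldimethylsilyloxy)-4-oxopentacos-16-en-2-yl methanesulfonate F4. This should eliminate in the same flask (Et3N, then DBU if needed) to (2E,6R,16Z)-6-(tert-butyldimethylsilyloxy)pentacosa-2,16-dien-4-one F5. Buffered HF·pyridine in THF would give (2E,6R,16Z)-6-hydroxypentacosa-2,16-dien-4-one F6. Wacker-type oxidative cyclisation (PdCl2(MeCN)2 cat., CuCl cat., Na2HPO4, O2, DME, 50 °C), by 6-endo oxypalladation and β-hydride elimination, should then give 16. This is a known reaction type for β-hydroxy enones and does not touch the carbinol C–O bond.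

Step 5. The product may be over-oxidised at its doubly activated methylene (ring C5), or the β-hydroxy ketone may eliminate or undergo retro-aldol cleavage in the hot suspension. The fallback sets out from 11 and returns at 13. It inverts the order of oxidation and unmasking, so the oxidant never meets a β-dicarbonyl. Parikh–Doering oxidation of 11 (SO3·pyridine, DMSO, i-Pr2NEt, CH2Cl2, 0 °C) would give (R,Z)-1-{2-[2-(tert-butyldimethylsilyloxy)henicos-12-en-1-yl]-1,3-dithian-2-yl}propan-2-one F7. The dithiane would then be removed as in step 4 (MeI, CaCO3, MeCN/THF/H2O) to give 13.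

**Further compounds**
F1 | step 3 | 2-lithio-1,3-dithiane | [Li]C1SCCCS1
F2 | step 3 | (R,Z)-1-(1,3-dithian-2-yl)henicos-12-en-2-ol | CCCCCCCC/C=C\CCCCCCCCC[C@@H](O)CC1SCCCS1
F3 | step 3 | tert-butyl{[(R,Z)-1-(1,3-dithian-2-yl)henicos-12-en-2-yl]oxy}dimethylsilane | CCCCCCCC/C=C\CCCCCCCCC[C@@H](O[Si](C)(C)C(C)(C)C)CC1SCCCS1
F4 | step 6 | (2S,6R,16Z)-6-(tert-butyldimethylsilyloxy)-4-oxopentacos-16-en-2-yl methanesulfonate | CCCCCCCC/C=C\CCCCCCCCC[C@@H](O[Si](C)(C)C(C)(C)C)CC(=O)C[C@H](C)OS(C)(=O)=O
F5 | step 6 | (2E,6R,16Z)-6-(tert-butyldimethylsilyloxy)pentacosa-2,16-dien-4-one | CCCCCCCC/C=C\CCCCCCCCC[C@@H](O[Si](C)(C)C(C)(C)C)CC(=O)/C=C/C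
F6 | step 6 | (2E,6R,16Z)-6-hydroxypentacosa-2,16-dien-4-one | CCCCCCCC/C=C\CCCCCCCCC[C@@H](O)CC(=O)/C=C/C
F7 | step 5 | (R,Z)-1-{2-[2-(tert-butyldimethylsilyloxy)henicos-12-en-1-yl]-1,3-dithian-2-yl}propan-2-one | CCCCCCCC/C=C\CCCCCCCCC[C@@H](O[Si](C)(C)C(C)(C)C)CC1(CC(C)=O)SCCCS1
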